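**Assumption:** the target is the (5E,7Z,12R,14Z) isomer encoded by the SMILES (prostanoid numbering used throughout); compounds 1, 2, 4 and 7 are taken as commercial.

## Retrosynthetic overview

1. 12 ⇐ 11: the C10–Br bond is made last by a new Lewis-base-relay α-bromination of the endocyclic enone.
2. 11 ⇐ 10 ⇐ 9: the C9 ketone is unveiled from a C9–OTBS carbinol. This carbonyl transposition turns an easily made E-alkylidene (chain anti to a temporary C12 ketone) into the 7Z dienone.
3. 9 ⇐ 8 ⇐ 6 + 7: the C12–C13 bond and the 12R centre come from 1,2-propargylation of the C12 ketone anti to the C9–OTBS group; semihydrogenation gives 14Z.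
4. 6 ⇐ 4 + 3: C7=C8 by aldol/dehydration; 3 ⇐ 1 + 2 by cross-metathesis (5E).
5. Rings: none is formed. The single cyclopentene ring is bought as enantiopure 4; its stereocentre relays chirality to C12 and is then erased.

## Route

**Step 1**
Reactants: 1 methyl hex-5-enoate; 2 (E)-but-2-enal (crotonaldehyde)
Product: 3 methyl (5E)-7-oxohept-5-enoate
Conditions: Hoveyda–Grubbs II (2 mol %), 2 (5 equiv), CH2Cl2, 40 °C
Reagents that add atoms: none
Why: Olefin cross-metathesis of a terminal alkene with crotonaldehyde gives the E-enal selectively, with propene lost.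

**Step 2**
Reactants: 4 (4R)-4-(tert-butyldimethylsilyloxy)cyclopent-2-en-1-one; 3 methyl (5E)-7-oxohept-5-enoate
Product: 5 methyl (5E)-7-hydroxy-7-[(1R,5S)-5-(tert-butyldimethylsilyloxy)-2-oxocyclopent-3-en-1-yl]hept-5-enoate (side chain trans to OTBS; carbinol epimers)
Conditions: LDA (1.05 equiv), THF, −78 °C; then 3, −78 °C; AcOH quench
Reagents that add atoms: none
Why: Kinetic α′-deprotonation gives the cross-conjugated lithium enolate (loss of silyloxide would give an antiaromatic cyclopentadienone, so it does not occur), which undergoes aldol 1,2-addition to the enal anti to OTBS; the new carbinol centres are removed in step 3.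

**Step 3**
Reactants: 5
Product: 6 methyl (5E,7E)-7-[(5S)-5-(tert-butyldimethylsilyloxy)-2-oxocyclopent-3-en-1-ylidene]hept-5-enoate
Conditions: MsCl, Et3N, CH2Cl2, −40 → 0 °C (no stronger base)
Reagents that add atoms: none
Why: Mesylation and E1cB elimination (aldol condensation) put the chain anti to the ketone, the usual preference for 2-alkylidenecyclopentenones with a secondary neighbouring carbon; Et3N alone is used to avoid γ-deprotonation at the silyloxy carbon.

**Step 4**
Reactants: 6; 7 oct-2-yne
Product: 8 methyl (5E,7E)-7-[(2R,5S)-5-(tert-butyldimethylsilyloxy)-2-hydroxy-2-(oct-2-yn-1-yl)cyclopent-3-en-1-ylidene]hept-5-enoate (ring oxygens cis)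
Conditions: 7, n-BuLi/TMEDA, THF, −20 °C; Ti(OiPr)4, −78 °C; then 6, −78 → −40 °C
Reagents that add atoms: none
Why: The allenyltitanium reagent adds 1,2 to the ketone through a cyclic SE2′ transition state at its CH2 terminus (propargylation), sparing the ester, and attacks anti to the 1,3-related OTBS group as in additions to 4-silyloxycyclopentenones, which sets C12 as R; the minor syn adduct is removed by chromatography here or at 10.

**Step 5**
Reactants: 8
Product: 9 methyl (5E,7E)-7-[(2R,5S)-5-(tert-butyldimethylsilyloxy)-2-hydroxy-2-[(2Z)-oct-2-en-1-yl]cyclopent-3-en-1-ylidene]hept-5-enoate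
Conditions: H2 (1 atm), Lindlar Pd, quinoline, EtOAc, 0 °C, stopped at 1 equiv uptake
Reagents that add atoms: none (H2 adds only hydrogen)
Why: Lindlar semihydrogenation delivers H2 syn to the alkyne to give the 14Z alkene, and the poisoned catalyst leaves the diene and ring alkene intact.

**Step 6**
Reactants: 9
Product: 10 methyl (5E,7E)-7-[(2R,5S)-2,5-dihydroxy-2-[(2Z)-oct-2-en-1-yl]cyclopent-3-en-1-ylidene]hept-5-enoate
Conditions: TBAF, THF, 0 °C; Et3N-deactivated silica
Reagents that add atoms: none
Why: Fluoride desilylation frees the secondary allylic alcohol under non-acidic conditions that the acid-sensitive tertiary dienyl carbinol tolerates.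

**Step 7**
Reactants: 10
Product: 11 methyl (5E,7Z,12R,14Z)-12-hydroxy-9-oxoprosta-5,7,10,14-tetraenoate
Conditions: activated MnO2 (20 equiv), CH2Cl2, rt
Reagents that add atoms: none
Why: MnO2 allylic oxidation touches only the secondary doubly allylic alcohol; the relay centre is erased, and because C9 is now the carbonyl the chain is syn to C=O, so the unchanged geometry is now labelled 7Z.

**Step 8**
Reactants: 11
Product: 12 bromovulone III, methyl (5E,7Z,12R,14Z)-10-bromo-12-hydroxy-9-oxoprosta-5,7,10,14-tetraenoate
Conditions: DMAP (0.3 equiv), CBr4 (1.2 equiv), CH2Cl2, 0 °C, dark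
Reagents that add atoms: carbon tetrabromide, BrC(Br)(Br)Br
Why: Proposed new method: DMAP adds reversibly to C11, the β-carbon of the only α-unsubstituted enone (the exocyclic acceptor is α-substituted and should not react); the ammonium enolate is C-brominated at C10 by halophilic attack on CBr4, and the CBr3⁻ counter-ion removes H-10 to expel DMAP (E1cB), giving the α-bromoenone and CHBr3. CBr4 does not form bromonium ions, so the 14Z alkene, the diene and the tertiary alcohol should survive; the closest known chemistry is the amine-mediated α-iodination of enones with I2/pyridine (Baylis–Hillman-type addition–halogenation–elimination) and bromination of preformed enolates with CBr4.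

## Compound list

1 | methyl hex-5-enoate | C=CCCCC(=O)OC | starting material
2 | (E)-but-2-enal | C/C=C/C=O | starting material
3 | methyl (5E)-7-oxohept-5-enoate | O=C/C=C/CCCC(=O)OC | intermediate
4 | (4R)-4-(tert-butyldimethylsilyloxy)cyclopent-2-en-1-one | O=C1C=C[C@H](O[Si](C)(C)C(C)(C)C)C1 | starting material
5 | methyl (5E)-7-hydroxy-7-[(1R,5S)-5-(TBSO)-2-oxocyclopent-3-en-1-yl]hept-5-enoate (C7 epimers) | O=C1C=C[C@H](O[Si](C)(C)C(C)(C)C)[C@H]1C(O)/C=C/CCCC(=O)OC | intermediate
6 | methyl (5E,7E)-7-[(5S)-5-(TBSO)-2-oxocyclopent-3-en-1-ylidene]hept-5-enoate | O=C1C=C[C@H](O[Si](C)(C)C(C)(C)C)/C1=C\C=C\CCCC(=O)OC | intermediate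
7 | oct-2-yne | CC#CCCCCC | starting material
8 | methyl (5E,7E)-7-[(2R,5S)-5-(TBSO)-2-hydroxy-2-(oct-2-yn-1-yl)cyclopent-3-en-1-ylidene]hept-5-enoate | CCCCCC#CC[C@@]1(O)C=C[C@H](O[Si](C)(C)C(C)(C)C)/C1=C\C=C\CCCC(=O)OC | intermediate
9 | methyl (5E,7E)-7-[(2R,5S)-5-(TBSO)-2-hydroxy-2-[(2Z)-oct-2-en-1-yl]cyclopent-3-en-1-ylidene]hept-5-enoate | CCCCC/C=C\C[C@@]1(O)C=C[C@H](O[Si](C)(C)C(C)(C)C)/C1=C\C=C\CCCC(=O)OC | intermediate
10 | methyl (5E,7E)-7-[(2R,5S)-2,5-dihydroxy-2-[(2Z)-oct-2-en-1-yl]cyclopent-3-en-1-ylidene]hept-5-enoate | CCCCC/C=C\C[C@@]1(O)C=C[C@H](O)/C1=C\C=C\CCCC(=O)OC | intermediate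
11 | methyl (5E,7Z,12R,14Z)-12-hydroxy-9-oxoprosta-5,7,10,14-tetraenoate | CCCCC/C=C\C[C@@]1(O)C=CC(=O)/C1=C\C=C\CCCC(=O)OC | intermediate
12 | bromovulone III, methyl (5E,7Z,12R,14Z)-10-bromo-12-hydroxy-9-oxoprosta-5,7,10,14-tetraenoate | CCCCC/C=C\C[C@@]1(O)C=C(Br)C(=O)/C1=C\C=C\CCCC(=O)OC | target

## Summary

Total step count: 8.
Longest linear sequence: 8 steps (1 → 3 → 5 → 6 → 8 → 9 → 10 → 11 → 12); 7 steps from 4.

Steps most likely to fail:

1. **Step 8 (proposed new bromination).** Risks are poor site selectivity between C11 and C7, or erosion of the 7Z geometry. Fallback with known chemistry: put the bromine in first. Treat (4S)-4-(TBSO)cyclopent-2-enone with Br2 then Et3N (α-bromoenone), reduce with NaBH4/CeCl3 (cis alcohol), protect with TBDPSCl, remove the TBS group with PPTS/MeOH, and oxidise with Dess–Martin periodinane to (R)-3-bromo-4-(TBDPSO)cyclopent-2-enone. Running steps 2–7 on this enone (P-2 nickel instead of Lindlar to spare the C–Br bond) ends directly at 12.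

2. **Step 4 (facial and regioselectivity of the propargylation on a cross-conjugated dienone).** Fallback: reverse the order of bond formation. Add the same titanium reagent to 4 itself, then TBAF/MnO2 to give (S)-4-hydroxy-4-(oct-2-ynyl)cyclopent-2-enone, Lindlar reduction, O-silylation, and aldol/dehydration with 3 last, followed by step 8 and desilylation. The drawback is that 7Z and 7E isomers form together and must be separated.

3. **Step 5 (over-reduction of the conjugated diene).** Fallback: avoid hydrogenation by delivering a preformed Z-alkene. Replace steps 4–5 with addition of (Z)-oct-2-enylbarium chloride (from (Z)-1-chlorooct-2-ene and activated barium), an allyl reagent class that adds at its α-carbon with retention of alkene geometry.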